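The numbers in the tables come from a simulation for substances that don't exist; the scatter is artificial.

Hold one difference fixed: if Q takes Z one for one and tightly, which is my assumption, then working catalyst minus Q still left stays constant. Two amounts enter, the charges of Z, 1.8 µM, and of Q, 1.4 µM. Count the Z scale from the charge of Q, not from zero, and define W, the excess of catalyst over Q, as 0.400 µM.

| setting | oak | flask |
|---|---|---|
| X | 0.10 M | 0.10 M |
| Z | 1.8 µM | 1.8 µM |
| Q | 1.4 µM | 1.4 µM |
| remark | the very flask that is asked about, followed so far |  |

oak run (percent of the X charged)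

| time / h | D / % | X / % |
|---|---|---|
| 0.250 | 6.2 | 95.8 |
| 0.667 | 8.5 | 89.7 |
| 1.33 | 13.4 | 87.9 |
| 2.00 | 19.7 | 81.0 |
| 3.00 | 26.0 | 74.1 |
| 4.00 | 33.6 | 65.8 |
| 5.00 | 40.3 | 60.3 |

(readings scatter by 1 percentage point)

- the earlier runs were read with a standard deviation of 1 percentage point
- no earlier run changes the charge of Z; that part of a forecast is a guess

* factor on the rate of making D when 30% of the X are converted if Z is charged twice over
* factor on the rate when 30% of the X are converted if Z is charged at 20 µM instead

Read the oak run, the very flask asked about: D reaches 6.2% by 0.250 h, climbing faster than on its later line from 19.7% at 2.00 h to 40.3% at 5.00 h. Take that line as W at work; 30% conversion lies on it, between 3.00 h and 4.00 h. At fixed X, let the rate follow working catalyst: doubling Z gives 5.50, and 20 µM gives 46.5. No earlier run changes Z, so both remain guesses.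

The forecast gives 5.5 and 46, on a steady rate that scales with the excess “The steady rate then scales with (Z − 1.4)”.

The flask gives 5.50 and 46.5.

    X + Z ⇌ J (K = 36.0 M⁻¹, k = 2100 M⁻¹ s⁻¹)
    J → Z + D (k = 6.90 s⁻¹)
    Z + Q → E (k = 6900 M⁻¹ s⁻¹)

Here J is Z holding X, and E is Z holding Q. In this flask Q, the limiting reagent of that capture, is down to 1.13% of its charge at 1.20 h, when the turning of J into Z + D has 17% of its turnover up to 12.0 h behind it, and E already stands at 76.9% of the catalyst, against 77.8% at 3.52 h, when 30% of the X are converted. W is 22.2% of the charge, and at 120 h Z holds 22.2% beside E at 77.8%; with Z at 20 µM, the excess is 93.0% of the charge, and Z itself stands at 28.6% of that catalyst at the same conversion.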